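**Plan**

1. Retrosynthesis: the five O-benzyl groups come off last; flavanone ring C is cut at O1–C2 and C4–C4a into 3,5-bis(benzyloxy)phenol (ring A, brought in whole) and an (R)-4-aryl-oxetan-2-one; the lactone goes back by an acetate aldol to a biaryl aldehyde; the C3'–C8'' biaryl bond is cut into 8-iodo-di-O-benzylacacetin and a formylaryl boronate.
2. Forward: the flavone unit is taken intact from acacetin, the future flavanone ring B is joined by Suzuki coupling, the C2–C3–C4 chain is added by aldol and stored as a β-lactone, flavanone ring A is fused on while ring C closes, and hydrogenolysis ends the route.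
3. Enabling feature: flavanone ring A is a phloroglucinol ring, so O1 and its ortho carbon C4a form a 1,3-O,C-dinucleophile with two symmetry-equivalent, triply activated ortho carbons (5,7-dioxygenation). It is matched to C2–C3–C4 as a 1,3-dielectrophile held in a strained four-membered lactone whose C4 (the future C2) is benzylic.
4. Stereochemistry: C2 is set as the (R)-carbinol in the HYTRA aldol, kept through lactonization (retention) and inverted once in the SN2 lactone opening to (2S); only a neutral hydrogenolysis follows.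

Key step: step 8

Assumption: rotation about the C3'–C8'' biaryl axis (three ortho oxygen substituents) is taken as fast at room temperature, as the target SMILES defines no axis, so the biaryl compounds are treated as single stereoisomers.

Abbreviations: Ar = 4-(benzyloxy)-3-[5,7-bis(benzyloxy)-2-(4-methoxyphenyl)-4-oxo-4H-chromen-8-yl]phenyl; HYTRA = 2-hydroxy-1,2,2-triphenylethyl acetate.

**Route**

Step 1
Reactants: 1 acacetin (5,7-dihydroxy-2-(4-methoxyphenyl)-4H-chromen-4-one)
Product: 2 5,7-bis(benzyloxy)-2-(4-methoxyphenyl)-4H-chromen-4-one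
Conditions: BnBr (3 equiv), K2CO3, DMF, 80 °C
Reagents that add atoms: benzyl bromide, BrCc1ccccc1
Why: Williamson ether synthesis, in which the chelated 5-OH is the slower site but should react in hot DMF with excess bromide, and no other nucleophilic site is present.

Step 2
Reactants: 2 5,7-bis(benzyloxy)-2-(4-methoxyphenyl)-4H-chromen-4-one
Product: 3 5,7-bis(benzyloxy)-8-iodo-2-(4-methoxyphenyl)-4H-chromen-4-one
Conditions: N-iodosuccinimide (1.1 equiv), CF3CO2H (0.3 equiv), MeCN/CH2Cl2, 0 °C to rt, dark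
Reagents that add atoms: N-iodosuccinimide, O=C1CCC(=O)N1I
Why: electrophilic aromatic iodination of the most electron-rich ring (flavone ring A), expected at C8 because the 5-O-benzyl group, turned away from the C4 carbonyl, screens C6, as is usual for 5,7-dialkoxyflavones.

Step 3
Reactants: 4 4-(benzyloxy)-3-bromobenzaldehyde
Product: 5 4-(benzyloxy)-3-(4,4,5,5-tetramethyl-1,3,2-dioxaborolan-2-yl)benzaldehyde
Conditions: bis(pinacolato)diboron, Pd(dppf)Cl2 (3 mol%), KOAc, 1,4-dioxane, 90 °C
Reagents that add atoms: bis(pinacolato)diboron, CC1(C)OB(OC1(C)C)B1OC(C)(C)C(C)(C)O1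
Why: Miyaura borylation, in which the weak base KOAc should suppress biaryl homocoupling and the aldehyde is tolerated.

Step 4
Reactants: 3 5,7-bis(benzyloxy)-8-iodo-2-(4-methoxyphenyl)-4H-chromen-4-one; 5 4-(benzyloxy)-3-(4,4,5,5-tetramethyl-1,3,2-dioxaborolan-2-yl)benzaldehyde
Product: 6 4-(benzyloxy)-3-[5,7-bis(benzyloxy)-2-(4-methoxyphenyl)-4-oxo-4H-chromen-8-yl]benzaldehyde (Ar–CHO)
Conditions: Pd(OAc)2 (5 mol%), SPhos (10 mol%), K3PO4, toluene/H2O (10:1), 90 °C
Reagents that add atoms: none
Why: Suzuki–Miyaura coupling, for which a dialkylbiarylphosphine ligand is chosen because the biaryl is tri-ortho-substituted and the iodide is electron-rich; the non-enolizable aldehyde should survive the aqueous phosphate.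

Step 5
Reactants: 6 Ar–CHO; 7 (R)-2-hydroxy-1,2,2-triphenylethyl acetate ((R)-HYTRA)
Product: 9 (R)-2-hydroxy-1,2,2-triphenylethyl (R)-3-Ar-3-hydroxypropanoate, via dilithium enolate of (R)-HYTRA 8 (not isolated)
Conditions: 7, LiN(iPr)2 (2.2 equiv), THF, −78 to 0 °C; then 6 in THF, −100 °C; aq NH4Cl
Reagents that add atoms: none
Why: auxiliary-controlled acetate aldol addition, in which the doubly deprotonated (R)-HYTRA should attack the Re face of the aldehyde to set the (R)-carbinol, the minor diastereomer being removable by crystallization or chromatography, and the aldehyde should react far faster than the flavone carbonyl at this temperature.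

Step 6
Reactants: 9 (R)-2-hydroxy-1,2,2-triphenylethyl (R)-3-Ar-3-hydroxypropanoate
Product: 10 (R)-3-Ar-3-hydroxypropanoic acid
Conditions: LiOH·H2O, THF/MeOH/H2O, rt to 40 °C; then 1 M HCl to pH 3, 0 °C
Reagents that add atoms: lithium hydroxide, [Li+].[OH-]
Why: ester saponification by acyl–oxygen cleavage, which leaves the carbinol stereocenter untouched and releases the auxiliary diol for recovery.

Step 7
Reactants: 10 (R)-3-Ar-3-hydroxypropanoic acid
Product: 11 (R)-4-Ar-oxetan-2-one
Conditions: bis(2-oxo-3-oxazolidinyl)phosphinic chloride (BOPCl), Et3N, CH2Cl2, 0 °C to rt; cold neutral work-up, used at once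
Reagents that add atoms: none
Why: β-lactonization by carboxyl activation (the mixed phosphinic anhydride is attacked by the β-hydroxyl), so the C–O bond at the stereocenter is not broken and the configuration should be retained.

Step 8
Reactants: 11 (R)-4-Ar-oxetan-2-one; 12 3,5-bis(benzyloxy)phenol
Product: 16 (2S)-5,7-bis(benzyloxy)-2-Ar-chroman-4-one, via sodium 3,5-bis(benzyloxy)phenoxide 13 (not isolated), via sodium (S)-3-Ar-3-[3,5-bis(benzyloxy)phenoxy]propanoate 14 (not isolated), via mixed trifluoroacetic anhydride of that acid 15 (not isolated)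
Conditions: 12, NaH (1.0 equiv), 15-crown-5, THF, 0 °C; 11, −20 °C to rt; then CH2Cl2, (CF3CO)2O, −20 to 0 °C
Reagents that add atoms: none
Why: Proposed new method: the crown-ether-separated phenoxide 13 should attack the benzylic C4 of the oxetan-2-one in an SN2 alkyl–oxygen opening driven by release of the four-membered ring strain with carboxylate as leaving group, which forms O1–C2 with inversion, and trifluoroacetic anhydride then turns carboxylate 14 into mixed anhydride 15, which acylates the ring carbon ortho to the new ether oxygen and forms C4–C4a. The closest known reaction type is the opening of β-propiolactone and 4-alkyl β-lactones by phenoxides to 3-aryloxyalkanoic acids and their separate cycloacylation to chroman-4-ones; the 4-aryl lactone and the one-pot union are the new elements. Flavanone ring C closes by a 6-exo-trig electrophilic aromatic acylation, for which the ring of 12 carries three activating oxygen substituents, so that no added Lewis or Brønsted acid should be needed. The C2 stereocenter is substrate-controlled: it is the (R)-lactone carbon inverted once to (2S), and no stereoinduction is asked of the step. The step needs alkyl–oxygen over acyl–oxygen cleavage (favoured by a weakly basic phenoxide and a benzylic carbon), SN2 over ionization (non-ionizing solvent and low temperature; an ionized lactone should fragment to styrene and CO2, which costs material and not enantiomeric purity) and O- over C-alkylation (secured by the two benzyl ethers of 12). Regiochemistry of the acylation is no issue because the two ortho carbons of 12 are equivalent by symmetry.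

Step 9
Reactants: 16 (2S)-5,7-bis(benzyloxy)-2-Ar-chroman-4-one
Product: 17 (2S)-2,3-dihydropodocarpusflavone A
Conditions: H2 (1 atm), 10% Pd/C, EtOAc/MeOH, rt, stopped at complete debenzylation
Reagents that add atoms: none
Why: hydrogenolysis of the five benzyl ethers under neutral conditions, which should leave the flavone C2=C3 bond and both carbonyls alone and cannot epimerize C2, since that requires base-mediated ring opening to the chalcone.

**Compound list**

1 | acacetin | COc1ccc(-c2cc(=O)c3c(O)cc(O)cc3o2)cc1 | starting material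
2 | 5,7-bis(benzyloxy)-2-(4-methoxyphenyl)-4H-chromen-4-one | COc1ccc(-c2cc(=O)c3c(OCc4ccccc4)cc(OCc4ccccc4)cc3o2)cc1 | intermediate
3 | 5,7-bis(benzyloxy)-8-iodo-2-(4-methoxyphenyl)-4H-chromen-4-one | COc1ccc(-c2cc(=O)c3c(OCc4ccccc4)cc(OCc4ccccc4)c(I)c3o2)cc1 | intermediate
4 | 4-(benzyloxy)-3-bromobenzaldehyde | O=Cc1ccc(OCc2ccccc2)c(Br)c1 | starting material
5 | 4-(benzyloxy)-3-(4,4,5,5-tetramethyl-1,3,2-dioxaborolan-2-yl)benzaldehyde | O=Cc1ccc(OCc2ccccc2)c(B2OC(C)(C)C(C)(C)O2)c1 | intermediate
6 | 4-(benzyloxy)-3-[5,7-bis(benzyloxy)-2-(4-methoxyphenyl)-4-oxo-4H-chromen-8-yl]benzaldehyde (Ar–CHO) | COc1ccc(-c2cc(=O)c3c(OCc4ccccc4)cc(OCc4ccccc4)c(-c4cc(C=O)ccc4OCc4ccccc4)c3o2)cc1 | intermediate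
7 | (R)-2-hydroxy-1,2,2-triphenylethyl acetate ((R)-HYTRA) | CC(=O)O[C@H](c1ccccc1)C(O)(c1ccccc1)c1ccccc1 | starting material
8 | dilithium enolate of (R)-HYTRA | [Li+].[Li+].C=C([O-])O[C@H](c1ccccc1)C([O-])(c1ccccc1)c1ccccc1 | intermediate (not isolated)
9 | (R)-2-hydroxy-1,2,2-triphenylethyl (R)-3-Ar-3-hydroxypropanoate | COc1ccc(-c2cc(=O)c3c(OCc4ccccc4)cc(OCc4ccccc4)c(-c4cc([C@H](O)CC(=O)O[C@H](c5ccccc5)C(O)(c5ccccc5)c5ccccc5)ccc4OCc4ccccc4)c3o2)cc1 | intermediate
10 | (R)-3-Ar-3-hydroxypropanoic acid | COc1ccc(-c2cc(=O)c3c(OCc4ccccc4)cc(OCc4ccccc4)c(-c4cc([C@H](O)CC(=O)O)ccc4OCc4ccccc4)c3o2)cc1 | intermediate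
11 | (R)-4-Ar-oxetan-2-one | COc1ccc(-c2cc(=O)c3c(OCc4ccccc4)cc(OCc4ccccc4)c(-c4cc([C@H]5CC(=O)O5)ccc4OCc4ccccc4)c3o2)cc1 | intermediate
12 | 3,5-bis(benzyloxy)phenol | Oc1cc(OCc2ccccc2)cc(OCc2ccccc2)c1 | starting material
13 | sodium 3,5-bis(benzyloxy)phenoxide | [Na+].[O-]c1cc(OCc2ccccc2)cc(OCc2ccccc2)c1 | intermediate (not isolated)
14 | sodium (S)-3-Ar-3-[3,5-bis(benzyloxy)phenoxy]propanoate | [Na+].COc1ccc(-c2cc(=O)c3c(OCc4ccccc4)cc(OCc4ccccc4)c(-c4cc([C@@H](Oc5cc(OCc6ccccc6)cc(OCc6ccccc6)c5)CC(=O)[O-])ccc4OCc4ccccc4)c3o2)cc1 | intermediate (not isolated)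
15 | (S)-3-Ar-3-[3,5-bis(benzyloxy)phenoxy]propanoic trifluoroacetic anhydride | COc1ccc(-c2cc(=O)c3c(OCc4ccccc4)cc(OCc4ccccc4)c(-c4cc([C@@H](Oc5cc(OCc6ccccc6)cc(OCc6ccccc6)c5)CC(=O)OC(=O)C(F)(F)F)ccc4OCc4ccccc4)c3o2)cc1 | intermediate (not isolated)
16 | (2S)-5,7-bis(benzyloxy)-2-Ar-chroman-4-one | COc1ccc(-c2cc(=O)c3c(OCc4ccccc4)cc(OCc4ccccc4)c(-c4cc([C@@H]5CC(=O)c6c(OCc7ccccc7)cc(OCc7ccccc7)cc6O5)ccc4OCc4ccccc4)c3o2)cc1 | intermediate
17 | (2S)-2,3-dihydropodocarpusflavone A | COc1ccc(-c2cc(=O)c3c(O)cc(O)c(-c4cc([C@@H]5CC(=O)c6c(O)cc(O)cc6O5)ccc4O)c3o2)cc1 | target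

**Step count**

Total: 9 steps. Longest linear sequence: 8 steps (1, 2, 4, 5, 6, 7, 8, 9, from acacetin).

**Steps most likely to fail**

1. Step 8 (Proposed new method). What may go wrong:
   - attack of the phenoxide at the lactone carbonyl (acyl–oxygen cleavage, then retro-aldol or elimination);
   - ionization of the benzylic C–O bond with loss of CO2;
   - acid-induced cleavage of the benzylic aryl ether during the acylation stage;
   - intermolecular trifluoroacetylation of the electron-rich ring before ring closure.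

   Fallback (known chemistry, building the flavanone through the C2–C1' bond instead): setting out from iodide 3, Suzuki coupling with commercial [2-(benzyloxy)-5-chlorophenyl]boronic acid (Pd(PPh3)4, Na2CO3, DME/H2O, 85 °C, the C–Cl bond being left intact) should give 5,7-bis(benzyloxy)-8-[2-(benzyloxy)-5-chlorophenyl]-2-(4-methoxyphenyl)-4H-chromen-4-one F1. Borylation of the chloride (Pd2(dba)3, XPhos, B2(OH)4, KOAc, EtOH, 80 °C) should give the boronic acid Ar–B(OH)2 F2. In parallel, commercial 5,7-dihydroxychromone is benzylated (BnBr, K2CO3, DMF) to 5,7-bis(benzyloxy)-4H-chromen-4-one F3. Base-free asymmetric conjugate addition of F2 to F3 (Pd(OCOCF3)2 with the t-BuPyOx enantiomer that gives the (2S) adduct, NH4PF6, H2O, ClCH2CH2Cl, 60 °C) returns to the route at 16.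

2. Step 7. What may go wrong: decarboxylative fragmentation of the electron-rich 4-aryl lactone during formation or isolation, or activation of the hydroxyl instead of the carboxyl (inversion or elimination).

   Fallback (no lactone): setting out from acid 10, alkylation of the carboxylate (allyl bromide, KHCO3, DMF, rt) should give allyl (R)-3-Ar-3-hydroxypropanoate F4. Intermolecular Mitsunobu etherification with phenol 12 (PPh3, diisopropyl azodicarboxylate, toluene, 0 °C) should give, with inversion, allyl (S)-3-Ar-3-[3,5-bis(benzyloxy)phenoxy]propanoate F5. Neutral deallylation (Pd(PPh3)4, morpholine, THF, rt), chosen to avoid hydroxide-induced β-elimination of the aryloxide, should give (S)-3-Ar-3-[3,5-bis(benzyloxy)phenoxy]propanoic acid F6. Cycloacylation of F6 ((CF3CO)2O, CH2Cl2, 0 °C) returns to the route at 16.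

3. Step 5. What may go wrong: poor facial selectivity if solubility forces a higher temperature, enolate addition to the flavone carbonyl, or retro-aldol on warming.

   Fallback (stereocenter set by reduction instead of C–C bond formation): setting out from aldehyde 6, Roskamp homologation (ethyl diazoacetate, SnCl2 cat., CH2Cl2, rt) should give ethyl 3-Ar-3-oxopropanoate F7. Asymmetric transfer hydrogenation (RuCl[(R,R)-TsDPEN](p-cymene), HCO2H/Et3N, rt), which by the usual aryl-ketone model should deliver the (R)-carbinol, should give ethyl (R)-3-Ar-3-hydroxypropanoate F8. Saponification (LiOH, THF/H2O, then dilute HCl) returns to the route at 10.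

**Further compounds**

F1 | step 8 | 5,7-bis(benzyloxy)-8-[2-(benzyloxy)-5-chlorophenyl]-2-(4-methoxyphenyl)-4H-chromen-4-one | COc1ccc(-c2cc(=O)c3c(OCc4ccccc4)cc(OCc4ccccc4)c(-c4cc(Cl)ccc4OCc4ccccc4)c3o2)cc1
F2 | step 8 | {4-(benzyloxy)-3-[5,7-bis(benzyloxy)-2-(4-methoxyphenyl)-4-oxo-4H-chromen-8-yl]phenyl}boronic acid | COc1ccc(-c2cc(=O)c3c(OCc4ccccc4)cc(OCc4ccccc4)c(-c4cc(B(O)O)ccc4OCc4ccccc4)c3o2)cc1
F3 | step 8 | 5,7-bis(benzyloxy)-4H-chromen-4-one | O=c1ccoc2cc(OCc3ccccc3)cc(OCc3ccccc3)c12
F4 | step 7 | allyl (R)-3-Ar-3-hydroxypropanoate | COc1ccc(-c2cc(=O)c3c(OCc4ccccc4)cc(OCc4ccccc4)c(-c4cc([C@H](O)CC(=O)OCC=C)ccc4OCc4ccccc4)c3o2)cc1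
F5 | step 7 | allyl (S)-3-Ar-3-[3,5-bis(benzyloxy)phenoxy]propanoate | COc1ccc(-c2cc(=O)c3c(OCc4ccccc4)cc(OCc4ccccc4)c(-c4cc([C@@H](Oc5cc(OCc6ccccc6)cc(OCc6ccccc6)c5)CC(=O)OCC=C)ccc4OCc4ccccc4)c3o2)cc1
F6 | step 7 | (S)-3-Ar-3-[3,5-bis(benzyloxy)phenoxy]propanoic acid | COc1ccc(-c2cc(=O)c3c(OCc4ccccc4)cc(OCc4ccccc4)c(-c4cc([C@@H](Oc5cc(OCc6ccccc6)cc(OCc6ccccc6)c5)CC(=O)O)ccc4OCc4ccccc4)c3o2)cc1
F7 | step 5 | ethyl 3-Ar-3-oxopropanoate | COc1ccc(-c2cc(=O)c3c(OCc4ccccc4)cc(OCc4ccccc4)c(-c4cc(C(=O)CC(=O)OCC)ccc4OCc4ccccc4)c3o2)cc1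
F8 | step 5 | ethyl (R)-3-Ar-3-hydroxypropanoate | COc1ccc(-c2cc(=O)c3c(OCc4ccccc4)cc(OCc4ccccc4)c(-c4cc([C@H](O)CC(=O)OCC)ccc4OCc4ccccc4)c3o2)cc1
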